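Follow the solid substrate through this flask: it leaves by two doors, for the protic impurity quenches it and it also dissolves, and in the scheme the quenched substrate reacts no further.

solid substrate 0.033 M; solid reagent 0.0363 M; protic impurity 0.0330 M; time 1.0 h

    solid substrate ⇌ dissolved substrate, rate k1*(cs1 - [dissolved substrate]) while solid is left; crystals form when [dissolved substrate] > cs1 (cs1 = 22 mM, k1 = 0.054 /min)
    dissolved substrate + partner → target (k2 = 1.5 /M/min)
    2 dissolved substrate → side product (k3 = 1.6 /M/min)
    solid reagent ⇌ partner, rate k4*(cs4 - [partner]) while solid is left; crystals form when [partner] > cs4 (cs4 = 14 mM, k4 = 0.016 /min)
    crystals ⇌ target, rate k5*(cs5 - [target]) while solid is left; crystals form when [target] > cs5 (cs5 = 16 mM, k5 = 0.53 /min)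
    solid substrate + protic impurity → quenched substrate (k6 = 2.5 /M/min)

- percentages count the solid substrate that a species holds: one side product counts as two
- target is meant together with its crystals
- two of one species on the left: rate k times its square, two consumed each time
- solid, in amounts per volume of the solution: solid substrate, solid reagent, crystals
- at the start none of the solid substrate is in solution
- at the start none of the solid reagent is in solution
- what has only dissolved of solid substrate counts as not reacted
- the reaction counts as stopped when no species that holds the solid substrate changes by six tenths of a point or more over the second half of the time
- run time (flask): 1.0 h

- the state of affairs at 1.0 h: stopped, and by what, or still going (for what has run out or reacted, a solid counts together with what of it has only dissolved) (all of the solid substrate has reacted / the partner has run out first / it is still moving)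
- part of the solid substrate that has turned into other species by 1.0 h (what has only dissolved does not count)
- amount of target at 1.0 h, in percent of the solid substrate charged
- amount of side product at 1.0 h, in percent of the solid substrate charged

I built the flask up one process at a time, with x the fraction of the charge still solid. With the quench running by itself, the half-life of 0.14 h was shorter than the time of 1.0 h, and with equal charges the second-order integral gave 83.2% quenched.

Then I added dissolving, whose rate as a fraction of the charge, from an empty solution, is a = 0.0360 /min, and I held the impurity at its charge, so that the quench became pseudo-first-order with b = 0.0825 /min. The rate law and its closed form were:

dx/dt = −a − b·x, so x reaches zero at t = ln(1 + ρ)/b, with ρ = b/a = 2.29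

quench share = 1 − ln(1 + ρ)/ρ = 48.0%

That quench share, the fraction of the charge the impurity takes before the solid is gone, came out lower than the first figure, and in this reckoning the solid was gone by 0.241 h. Holding the impurity at its charge and the solution empty were my two simplifications.

Last came the rest. The solid reagent dissolves more slowly, at a rate of 0.00679 /min as a fraction of the substrate charge, so I left the partner out and let the remaining 52.0% dimerise from that moment:

pool at the end = start/(1 + 2·k·c·start·t) = 14.8%

Here k is the dimerisation constant, c the charge and t the time remaining. My conversion was therefore 85.2%.

The forecast put conversion higher than my figure; its verdict was “it is still moving”, with conversion 88.5% (85% to 92%), target 8.5% (6.5% to 11%) and side product 34% (29% to 39%), on the ground that “the dissolved substrate mostly dimerises because the partner only trickles in slowly”.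

This flask gave the verdict “it is still moving”, with conversion 88.3%, target 7.72% and side product 33.1%, and with quenched substrate at 47.5% against my 48.0%. The neighbour flask with 0.020 M of protic impurity had ρ = 1.39, so its quench share came to 37.3%, and that neighbour held 35.7% of quenched substrate. This flask had not come to rest at 1.0 h: dissolved substrate went from 26.3% at 0.500 h to 11.7%. At 10.0 h this flask read conversion >99.9%, side product 36.6% and target 15.9%, with quenched substrate unmoved at 47.5%.

The constants belong to no real substance, and the outcome is calculated.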